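- In a one-step world, substrate passes straight to ring, and a flask is told by the share of the charge that becomes ring per minute and by how that share climbs with temperature. I had two runs at c_substrate 2.1 M and 4 flasks to judge at 1.5 M.

| flask | substrate | temperature | remark | time |
|---|---|---|---|---|
| south-east | 2.1 M | 5 °C | run made earlier |  |
| north | 2.1 M | 40 °C | run made earlier |  |
| winter | 1.5 M | 10 °C |  | 3.0 min |
| noon | 1.5 M | 70 °C |  | 3.0 min |
| midnight | 1.5 M | 30 °C |  | 3.0 min |
| dusk | 1.5 M | 50 °C |  | 3.0 min |

- south-east (time / min: ring / %): 0.167: 1.0; 0.500: 1.3; 0.833: 1.0; 1.33: 0.2; 2.00: 1.7; 2.50: 1.0; 3.00: 3.2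
- north (time / s: ring / %): 10.0: 5.7; 12.0: 6.7; 20.0: 6.8; 25.0: 9.8; 30.0: 11.4; 40.0: 14.2

(standard deviation of a reading: 1 percentage point)

- the flask with the highest amount of ring, in percent of the substrate charged ("all alike" if they lie within 1.5 percentage points) (winter / noon / midnight / dusk / all alike)
- final ring, as a percentage of the substrate charged, in winter
- final ring, as a percentage of the substrate charged, in noon
- final ring, as a percentage of the substrate charged, in midnight
- final ring, as a percentage of the substrate charged, in dusk

- the earlier runs were read with a standard deviation of 1 percentage point
- a reading or a percentage of ring counts all its forms, free or not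

- The last 3 south-east readings, summed over their times, gave 0.00787 min⁻¹ of the charge, and the last north reading gave 0.213 min⁻¹. I took this share to be independent of c_substrate.
- In logarithms, that rise is 1.43 powers of ten over 35.0 K. The rise came to 24.4 K per power of ten, and I call this warming, which multiplies the rate by ten, the decade span.
- Carried to winter, the span gave 3.78% of ring in 3.0 min, which is believable. Carried to noon, it gave 1080%, yet the charge is 100%, so the two numbers seemed to clash.
- The clash cleared when I read the span as a statement about the rate while ring was low, at 14.2% or below in the readings of the runs. At that rate, noon would use its substrate, the limiting reagent, in 0.278 min, so the rate cannot hold for the whole run, and the charge caps ring in noon.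
- The north run's ring per minute since the start read 0.342 min⁻¹ at the first reading and 0.213 min⁻¹ at the last, each reading with a scatter of 1 percentage point, so I held the charge as a ceiling for noon, not as a value for it.
- The forecast, which differed from my ceiling by giving noon a value, named noon as highest, with 4% in winter, 21% in midnight, 58% in dusk and 85% in noon, and it noted possible causes of curvature, “none of which these runs can exclude”.
- The flasks gave noon as highest, with 3.31% of ring in winter, 18.3% in midnight, 43.4% in dusk and 55.2% in noon.

    substrate → ring (k = 0.0170 s⁻¹, Ea = 82.0 kJ mol⁻¹)
    2 substrate → open dimer (k = 0.0190 M⁻¹ s⁻¹, Ea = 60.0 kJ mol⁻¹)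
    substrate + ring ⇌ idle adduct, settled at all times (K = 0.330 M⁻¹, ΔH = −24.0 kJ mol⁻¹)
    (constants at 50 °C)

- Winter came in 0.47 points below my reckoning. I then used the same span on a repeat of winter at 25 °C, and my reckoning gave 15.5% of ring, and at that rate the charge would last 19.4 min, so the cap was not reached by the reckoning. That neighbour flask gave 12.9% of ring, with 31.9% of the substrate remaining and 52.0% standing as open dimer.

The earlier runs and the new flask stem from a simulated flask for an exercise, and the scatter is random.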